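**Strategy.** Ring B is disconnected at C5–C6 and C9–C10 (labdane numbering), the two bonds that tie the C6–C7(O)–C8=C9 unit to ring A. One radical [4+2] annulation forms both: the α-keto radical at C6 of a bromomethyl enone adds to the hydrogen-bearing alkene carbon (C5) of 1,3,3-trimethylcyclohexene, and the tertiary C10 radical closes ring B 6-endo on the enone β-carbon C9. The step exploits the C7 oxygen of ring B, flanked by C6H2 and the C8=C9 alkene, and sets the trans C5–H/C10–CH3 ring fusion. Both precursors are achiral: a bromo enone from methyl geranate and the ring A alkene. A reagent-controlled CBS reduction then sets C7 and selects the (5R,10R) series.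

Key step: step 6

Remark on numbering: C1–C20 are labdane locants; in the naphthalene names C-1 = C9, C-2 = C8, C-3 = C7, C-4 = C6, C-4a = C5 and C-8a = C10.
Assumption: methyl geranate is used as the pure (2E) isomer; material that holds the (2Z) isomer is purified by chromatography first.
Remark: 11 and 12 are racemates; their SMILES show the enantiomer that leads to the target. The absolute configuration is fixed in step 7, where the diastereomer from the other enantiomer is removed, so at most half of 12 is carried on.

Step 1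
Reactants: 1 methyl (2E)-3,7-dimethylocta-2,6-dienoate (methyl geranate)
Product: 2 methyl (2E)-3-methyl-6-oxohex-2-enoate
Conditions: O3, CH2Cl2/MeOH, −78 °C; then Me2S, −78 → 23 °C
Reagents that add atoms: ozone, O=[O+][O-]
Why: Ozonolysis with reductive work-up; the electron-rich trisubstituted 6,7-alkene reacts far faster than the ester-conjugated 2,3-alkene, so one equivalent of ozone should cleave only the isopropylidene end.

Step 2
Reactants: 2 methyl (2E)-3-methyl-6-oxohex-2-enoate; 3 3-(triphenylphosphoranylidene)butan-2-one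
Product: 4 methyl (2E,6E)-3,7-dimethyl-8-oxonona-2,6-dienoate
Conditions: toluene, 90 °C
Reagents that add atoms: none
Why: Wittig olefination with a stabilized, α-branched keto ylide, which should give the (E)-trisubstituted enone under thermodynamic control.

Step 3
Reactants: 4 methyl (2E,6E)-3,7-dimethyl-8-oxonona-2,6-dienoate
Product: 6 methyl (2E,6E)-9-bromo-3,7-dimethyl-8-oxonona-2,6-dienoate, via trimethylsilyl dienol ether 5 (not isolated)
Conditions: Me3SiOTf, Et3N, CH2Cl2, 0 °C; then NBS, THF, −78 °C
Reagents that add atoms: N-bromosuccinimide, O=C1CCC(=O)N1Br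
Why: Soft enolization takes the kinetic proton of the methyl ketone to give the cross-conjugated silyl dienol ether, whose terminal carbon is brominated by NBS (α-halogenation of a silyl enol ether), while the ester and both trisubstituted alkenes stay untouched.

Step 4
Reactants: 7 2,2,6-trimethylcyclohexan-1-one
Product: 9 2,6,6-trimethylcyclohex-1-en-1-yl trifluoromethanesulfonate, via potassium enolate 8 (not isolated)
Conditions: KN(SiMe3)2, THF, −78 → 0 °C; then PhNTf2, −78 → 23 °C
Reagents that add atoms: N-phenylbis(trifluoromethanesulfonimide), O=S(=O)(N(c1ccccc1)S(=O)(=O)C(F)(F)F)C(F)(F)F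
Why: Enol triflate formation; C6 carries the only enolizable hydrogen, so deprotonation and O-sulfonylation give one regioisomer and erase the stereocenter of racemic 7.

Step 5
Reactants: 9 2,6,6-trimethylcyclohex-1-en-1-yl trifluoromethanesulfonate
Product: 10 1,3,3-trimethylcyclohex-1-ene
Conditions: Pd(OAc)2 (cat.), PPh3, HCO2H, Bu3N, DMF, 60 °C
Reagents that add atoms: none
Why: Palladium-catalysed formate reduction of an enol triflate (oxidative addition, decarboxylation of formate to a palladium hydride, reductive elimination), which replaces the triflate by hydrogen without moving the double bond.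

Step 6
Reactants: 6 methyl (2E,6E)-9-bromo-3,7-dimethyl-8-oxonona-2,6-dienoate; 10 1,3,3-trimethylcyclohex-1-ene
Product: 12 methyl (2E)-3-methyl-5-[rel-(4aR,8aR)-2,5,5,8a-tetramethyl-3-oxo-3,4,4a,5,6,7,8,8a-octahydronaphthalen-1-yl]pent-2-enoate, via tertiary bromo ketone 11 (not isolated)
Conditions: CuBr (10 mol %), 4,4'-di-tert-butyl-2,2'-bipyridine, 10 (8 equiv), 1,2-dichloroethane, 80 °C; then DBU, 80 °C
Reagents that add atoms: none
Why: Proposed new method: monovalent copper takes the bromine atom of 6 to give an electrophilic α-keto radical at C6 that adds to the hydrogen-bearing alkene carbon (C5) of the electron-rich alkene 10, the tertiary, nucleophilic C10 radical then adds to the enone β-carbon C9, and bromine transfer from CuBr2 to the tertiary α-keto radical at C8 gives 11, from which DBU removes HBr and equilibrates the product to the conjugated tetrasubstituted enone 12. The closest known reaction types are atom-transfer radical annulation (Kharasch addition of an α-halo carbonyl compound to an alkene followed by cyclization onto a tethered π-bond) and the 6-endo closure of 1-methyl-2-alkylcyclohexyl radicals in Mn(OAc)3-mediated polyene radical cyclizations. Ring B is the only ring closed and it closes 6-endo-trig, because the C8 methyl group and the polarity of the enone disfavour 5-exo attack at C8. C5 is set in the intermolecular addition and C10 in the ring closure, anti to each other through a chair-like transition state with the C5 side chain equatorial (trans ring fusion); absolute configuration is not controlled here, so 12 is a racemate. The step needs attack of the first radical at C5 and not at C10, secured by the tertiary radical that results, and it needs the side-chain alkene to stay out, secured by its conjugation with the ester, which makes it a poor partner for the electrophilic C6 and C8 radicals; 10 is used in excess to outrun self-reaction of 6.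

Step 7
Reactants: 12 methyl (2E)-3-methyl-5-[rel-(4aR,8aR)-2,5,5,8a-tetramethyl-3-oxo-3,4,4a,5,6,7,8,8a-octahydronaphthalen-1-yl]pent-2-enoate
Product: 13 methyl (2E)-5-[(3S,4aR,8aR)-3-hydroxy-2,5,5,8a-tetramethyl-3,4,4a,5,6,7,8,8a-octahydronaphthalen-1-yl]-3-methylpent-2-enoate
Conditions: (R)-2-methyl-CBS-oxazaborolidine (20 mol %), catecholborane, toluene, −78 °C; chromatographic separation of the diastereomers
Reagents that add atoms: none
Why: Corey–Bakshi–Shibata reduction under reagent control: the oxazaborolidine treats the methyl-bearing alkenyl carbon as the large group and should deliver hydride to the same local face of the ketone in both enantiomers of 12, setting C3 as S, so the (4aR,8aR) enantiomer gives the pseudoaxial alcohol 13 and the (4aS,8aS) enantiomer gives a pseudoequatorial diastereomer that is separated, which fixes the absolute configuration of the series.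

Step 8
Reactants: 13 methyl (2E)-5-[(3S,4aR,8aR)-3-hydroxy-2,5,5,8a-tetramethyl-3,4,4a,5,6,7,8,8a-octahydronaphthalen-1-yl]-3-methylpent-2-enoate
Product: 14 (2E)-5-[(3S,4aR,8aR)-3-hydroxy-2,5,5,8a-tetramethyl-3,4,4a,5,6,7,8,8a-octahydronaphthalen-1-yl]-3-methylpent-2-en-1-ol
Conditions: i-Bu2AlH, CH2Cl2, −78 °C; aq. potassium sodium tartrate
Reagents that add atoms: none
Why: 1,2-Reduction of the conjugated ester to the primary allylic alcohol by the aluminium hydride, with the secondary alcohol carried as its aluminium alkoxide and the tetrasubstituted alkene inert.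

Step 9
Reactants: 14 (2E)-5-[(3S,4aR,8aR)-3-hydroxy-2,5,5,8a-tetramethyl-3,4,4a,5,6,7,8,8a-octahydronaphthalen-1-yl]-3-methylpent-2-en-1-ol
Product: 15 (2E)-5-[(3S,4aR,8aR)-3-(acetyloxy)-2,5,5,8a-tetramethyl-3,4,4a,5,6,7,8,8a-octahydronaphthalen-1-yl]-3-methylpent-2-en-1-yl acetate
Conditions: Ac2O, pyridine, DMAP (cat.), CH2Cl2, 23 °C
Reagents that add atoms: acetic anhydride, CC(=O)OC(C)=O
Why: DMAP-catalysed acylation of both hydroxyl groups, with retention at C3 because no C–O bond of the substrate is broken.

**Compound list**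

1 | methyl (2E)-3,7-dimethylocta-2,6-dienoate (methyl geranate) | COC(=O)/C=C(\C)CCC=C(C)C | starting material
2 | methyl (2E)-3-methyl-6-oxohex-2-enoate | COC(=O)/C=C(\C)CCC=O | intermediate
3 | 3-(triphenylphosphoranylidene)butan-2-one | CC(=O)C(C)=P(c1ccccc1)(c1ccccc1)c1ccccc1 | starting material
4 | methyl (2E,6E)-3,7-dimethyl-8-oxonona-2,6-dienoate | COC(=O)/C=C(\C)CC/C=C(\C)C(C)=O | intermediate
5 | methyl (2E,6E)-3,7-dimethyl-8-[(trimethylsilyl)oxy]nona-2,6,8-trienoate (not isolated) | COC(=O)/C=C(\C)CC/C=C(\C)C(=C)O[Si](C)(C)C | intermediate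
6 | methyl (2E,6E)-9-bromo-3,7-dimethyl-8-oxonona-2,6-dienoate | COC(=O)/C=C(\C)CC/C=C(\C)C(=O)CBr | intermediate
7 | 2,2,6-trimethylcyclohexan-1-one (racemic) | CC1CCCC(C)(C)C1=O | starting material
8 | potassium 2,6,6-trimethylcyclohex-1-en-1-olate (not isolated) | CC1=C([O-])C(C)(C)CCC1.[K+] | intermediate
9 | 2,6,6-trimethylcyclohex-1-en-1-yl trifluoromethanesulfonate | CC1=C(OS(=O)(=O)C(F)(F)F)C(C)(C)CCC1 | intermediate
10 | 1,3,3-trimethylcyclohex-1-ene | CC1=CC(C)(C)CCC1 | intermediate
11 | methyl (2E)-5-(2-bromo-2,5,5,8a-tetramethyl-3-oxodecahydronaphthalen-1-yl)-3-methylpent-2-enoate; trans ring fusion, H-1 syn to H-4a, both C-2 epimers, racemate (not isolated) | COC(=O)/C=C(\C)CC[C@@H]1C(C)(Br)C(=O)C[C@@H]2C(C)(C)CCC[C@@]12C | intermediate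
12 | methyl (2E)-3-methyl-5-[rel-(4aR,8aR)-2,5,5,8a-tetramethyl-3-oxo-3,4,4a,5,6,7,8,8a-octahydronaphthalen-1-yl]pent-2-enoate (racemate) | COC(=O)/C=C(\C)CCC1=C(C)C(=O)C[C@@H]2C(C)(C)CCC[C@@]12C | intermediate
13 | methyl (2E)-5-[(3S,4aR,8aR)-3-hydroxy-2,5,5,8a-tetramethyl-3,4,4a,5,6,7,8,8a-octahydronaphthalen-1-yl]-3-methylpent-2-enoate | COC(=O)/C=C(\C)CCC1=C(C)[C@@H](O)C[C@@H]2C(C)(C)CCC[C@@]12C | intermediate
14 | (2E)-5-[(3S,4aR,8aR)-3-hydroxy-2,5,5,8a-tetramethyl-3,4,4a,5,6,7,8,8a-octahydronaphthalen-1-yl]-3-methylpent-2-en-1-ol | OC/C=C(\C)CCC1=C(C)[C@@H](O)C[C@@H]2C(C)(C)CCC[C@@]12C | intermediate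
15 | (2E)-5-[(3S,4aR,8aR)-3-(acetyloxy)-2,5,5,8a-tetramethyl-3,4,4a,5,6,7,8,8a-octahydronaphthalen-1-yl]-3-methylpent-2-en-1-yl acetate | CC(=O)OC/C=C(\C)CCC1=C(C)[C@@H](OC(C)=O)C[C@@H]2C(C)(C)CCC[C@@]12C | target

**Totals.** Total step count: 9. Longest linear sequence: 7 steps (1, 2, 3, 6, 7, 8, 9).

**Steps most likely to fail**

Step 6 (Proposed new method). Process at risk: slow addition of the C6 radical to the hindered ring alkene, so that reduction or self-coupling of 6 takes over, or loss of the C10 radical by bromine transfer and elimination before ring closure. Fallback with known chemistry, from 4 and 9 back to 12: the zinc enolate of 4 (LiN(SiMe3)2, then ZnCl2) is coupled with triflate 9 under zerovalent palladium catalysis (Pd(dba)2, P(t-Bu)3; α-alkenylation of a ketone enolate) to give methyl (2E,6E)-3,7-dimethyl-8-oxo-9-(2,6,6-trimethylcyclohex-1-en-1-yl)nona-2,6-dienoate F1. Hydrogen-atom transfer from an iron hydride (Fe(acac)3, PhSiH3, EtOH) to the ring alkene, followed by 6-endo Giese cyclization of the tertiary radical onto the enone, should give the saturated trans-fused ketone methyl (2E)-3-methyl-5-(2,5,5,8a-tetramethyl-3-oxodecahydronaphthalen-1-yl)pent-2-enoate F2. Its more substituted silyl enol ether, methyl (2E)-3-methyl-5-{2,5,5,8a-tetramethyl-3-[(trimethylsilyl)oxy]-1,4,4a,5,6,7,8,8a-octahydronaphthalen-1-yl}pent-2-enoate F3 (Me3SiOTf, Et3N), is dehydrogenated with Pd(OAc)2 (Saegusa–Ito oxidation) to 12.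

Step 7. Process at risk: poor facial selectivity in the mismatched pairing, where the reagent must deliver hydride syn to the angular methyl group, so that little of 13 forms. Fallback from 12 back to 15: reduction with (S)-2-methyl-CBS-oxazaborolidine and catecholborane is run as a kinetic resolution to about half conversion. The (4aR,8aR) enantiomer is then the matched one (hydride enters axially, anti to the angular methyl group) and should give the pseudoequatorial alcohol methyl (2E)-5-[(3R,4aR,8aR)-3-hydroxy-2,5,5,8a-tetramethyl-3,4,4a,5,6,7,8,8a-octahydronaphthalen-1-yl]-3-methylpent-2-enoate F4. i-Bu2AlH reduces the ester to (2E)-5-[(3R,4aR,8aR)-3-hydroxy-2,5,5,8a-tetramethyl-3,4,4a,5,6,7,8,8a-octahydronaphthalen-1-yl]-3-methylpent-2-en-1-ol F5. A double Mitsunobu reaction with acetic acid (PPh3, diisopropyl azodicarboxylate) acetylates the primary alcohol and inverts C3, which gives 15 directly.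

Step 3. Process at risk: enolization toward the γ-methylene group and bromination there, or loss of the labile bromomethyl ketone by self-alkylation and elimination on handling. Fallback from 2 back to 6: Wittig reaction of 2 with 2-(triphenylphosphoranylidene)propanal gives the enal methyl (2E,6E)-3,7-dimethyl-8-oxoocta-2,6-dienoate F6. (Bromomethyl)lithium, generated in the presence of the aldehyde from CH2Br2 and MeLi·LiBr at −78 °C, adds to give the bromohydrin methyl (2E,6E)-9-bromo-8-hydroxy-3,7-dimethylnona-2,6-dienoate F7. Dess–Martin oxidation of the bromohydrin gives 6.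

**Further compounds**

F1 | step 6 | methyl (2E,6E)-3,7-dimethyl-8-oxo-9-(2,6,6-trimethylcyclohex-1-en-1-yl)nona-2,6-dienoate | COC(=O)/C=C(\C)CC/C=C(\C)C(=O)CC1=C(C)CCCC1(C)C
F2 | step 6 | methyl (2E)-3-methyl-5-(2,5,5,8a-tetramethyl-3-oxodecahydronaphthalen-1-yl)pent-2-enoate; trans ring fusion, H-1 syn to H-4a, C-2 epimers, racemate | COC(=O)/C=C(\C)CC[C@@H]1C(C)C(=O)C[C@@H]2C(C)(C)CCC[C@@]12C
F3 | step 6 | methyl (2E)-3-methyl-5-{2,5,5,8a-tetramethyl-3-[(trimethylsilyl)oxy]-1,4,4a,5,6,7,8,8a-octahydronaphthalen-1-yl}pent-2-enoate; trans ring fusion, H-1 syn to H-4a, racemate | COC(=O)/C=C(\C)CC[C@@H]1C(C)=C(O[Si](C)(C)C)C[C@@H]2C(C)(C)CCC[C@@]12C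
F4 | step 7 | methyl (2E)-5-[(3R,4aR,8aR)-3-hydroxy-2,5,5,8a-tetramethyl-3,4,4a,5,6,7,8,8a-octahydronaphthalen-1-yl]-3-methylpent-2-enoate | COC(=O)/C=C(\C)CCC1=C(C)[C@H](O)C[C@@H]2C(C)(C)CCC[C@@]12C
F5 | step 7 | (2E)-5-[(3R,4aR,8aR)-3-hydroxy-2,5,5,8a-tetramethyl-3,4,4a,5,6,7,8,8a-octahydronaphthalen-1-yl]-3-methylpent-2-en-1-ol | OC/C=C(\C)CCC1=C(C)[C@H](O)C[C@@H]2C(C)(C)CCC[C@@]12C
F6 | step 3 | methyl (2E,6E)-3,7-dimethyl-8-oxoocta-2,6-dienoate | COC(=O)/C=C(\C)CC/C=C(\C)C=O
F7 | step 3 | methyl (2E,6E)-9-bromo-8-hydroxy-3,7-dimethylnona-2,6-dienoate (racemic at C-8) | COC(=O)/C=C(\C)CC/C=C(\C)C(O)CBr
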